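The numbers in the tables stem from a simulated flask for an exercise; the scatter is artificial.

Through the earlier runs one fork held steady: of what had reached target or isomer of the product by the last reading, between 17.1% (cedar) and 26.7% (larch) stood as isomer, while the total of the two ran from 23.0% in elm to 70.0% in cedar.

| flask | substrate | partner | second reagent | temperature | remark | time |
|---|---|---|---|---|---|---|
| elm | 0.14 M | 0.168 M | 0.14 M | −25 °C | run made earlier |  |
| cedar | 0.14 M | 0.168 M | 0.20 M | −14 °C | run made earlier |  |
| larch | 0.14 M | 0.168 M | 0.31 M | −25 °C | run made earlier |  |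
| maple | 0.14 M | 0.34 M | 0.14 M | −14 °C | run made earlier |  |
| zeta | 0.14 M | 0.168 M | 0.140 M | −20 °C | everything together at the start | 15 d |
| eta | 0.14 M | 0.168 M (fed, over 12 d) | 0.140 M |  | the addition at −40 °C, then warmed to −20 °C; the feed brings no volume worth counting | 15 d |
| beta | 0.14 M | 0.168 M (fed, over 12 d) | 0.140 M | −20 °C | all else is in the flask from the start; the feed brings no volume worth counting | 15 d |
| alpha | 0.14 M (in portions, 2, over 12 d) | 0.168 M | 0.140 M | −20 °C | first portion at the start, last at 12 d | 15 d |
| theta | 0.14 M | 0.168 M | 0.140 M |  | everything together at the start at −40 °C, warmed to −20 °C at 12 d | 15 d |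

| run | time / d | isomer of the product / % | target / % |
|---|---|---|---|
| elm | 1.25 | 0 | 2 |
| elm | 4.00 | 4 | 4 |
| elm | 8.00 | 2 | 11 |
| elm | 10.0 | 5 | 12 |
| elm | 15.0 | 4 | 19 |
| cedar | 1.25 | 5 | 11 |
| cedar | 4.00 | 8 | 28 |
| cedar | 8.00 | 10 | 43 |
| cedar | 10.0 | 14 | 47 |
| cedar | 15.0 | 12 | 58 |
| larch | 3.00 | 3 | 8 |
| larch | 6.00 | 9 | 16 |
| larch | 10.0 | 12 | 23 |
| larch | 12.0 | 11 | 26 |
| larch | 15.0 | 12 | 33 |
| maple | 1.25 | 3 | 10 |
| maple | 4.00 | 5 | 24 |
| maple | 8.00 | 8 | 33 |
| maple | 10.0 | 12 | 41 |
| maple | 15.0 | 14 | 47 |

(each reading ± 1.5 percentage points)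

* the flask with the highest amount of isomer of the product, in percent of the substrate charged ("all alike" if they lie within 1.5 percentage points) (zeta / eta / beta / alpha / theta / all alike)
* final isomer of the product, as a percentage of the substrate charged, in zeta
* final isomer of the product, as a percentage of the substrate charged, in eta
* final isomer of the product, as a percentage of the substrate charged, in beta
* final isomer of the product, as a percentage of the substrate charged, in alpha
* final isomer of the product, as a percentage of the substrate charged, in theta



You are taking over the bench, so here is what I would tell you about the new flasks.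

1. Carry the isomer share, the selectivity of this last fork: isomer over isomer plus target, pooled over the last readings of the earlier runs, which gives 21.1% as a reading, with its scatter.

2. For the total in zeta, note that from elm to larch the second reagent rose by a factor of 2.21 and the total by 1.96, so I scale the total in proportion to second reagent; since −20 °C lies between the temperatures of elm and cedar, I take the geometric mean of elm and of cedar scaled to zeta's charge, which gives 33.6%.

3. My own reckoning therefore expects zeta to hold 7.09% of isomer when you come at 15 d.

4. Leave the bath and the second reagent alone, since the total in cedar, warmer and richer in second reagent, stood higher than in elm; the feed over 12 d in beta and eta and the portions in alpha bring part of the charge in late, and eta and theta spend a stretch at −40 °C, so I expect zeta on top.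

5. The forecast says zeta, with 7.5% in zeta, 2.1% in eta, 5% in beta, 5% in alpha and 2.5% in theta, on the ground that “Isomer runs about 0.2–0.3 of target, noisy”; its zeta figure stands a little above mine.

    substrate + partner → intermediate (k = 7.80 × 10⁻⁴ M⁻¹ s⁻¹, Ea = 51.0 kJ mol⁻¹)
    second reagent + intermediate → target (k = 3.68 × 10⁻⁶ M⁻¹ s⁻¹, Ea = 73.0 kJ mol⁻¹)
    target ⇌ isomer of the product (K = 0.320, k = 3.77 × 10⁻⁵ s⁻¹, Ea = 76.0 kJ mol⁻¹, ΔH = −15.0 kJ mol⁻¹)
    partner ⇌ dormant form (K = 19.0, k = 1.56 × 10⁻⁵ s⁻¹, Ea = 78.0 kJ mol⁻¹, ΔH = −43.0 kJ mol⁻¹)
    (constants at −20 °C)

The flasks give 9.12% of isomer in zeta, more than eta at 2.86%, beta at 6.46%, alpha at 5.46% and theta at 3.16%. In zeta the isomer share at 15.0 d is 24.2% against the 21.1% read earlier, and target and isomer relax by the step between them alone with a half-life of 0.0516 d, shorter than the time. Take a neighbour of zeta charged with 0.35 M of second reagent: scaling 33.6% in proportion and applying the share gives 17.7% of isomer, and that neighbour holds 53.1% of target with 16.9% of isomer.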